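Assumption: compounds 2, 14, 18, 20 and 28 are taken as commercial. Ring-B atoms are called C1′–C6′ in the discussion, while the names of the chromene intermediates use chromene numbering (C6 = C1′, C7 = C2′, C8 = C3′, C8a = C4′, C4a = C5′, C5 = C6′).

## The problem

Kazinol B (29) is a (2S)-flavan. Ring A carries one hydroxyl (C7), ring C is a plain dihydropyran with the only stereocentre at C2, and ring B is a benzene substituted at five of its six positions. Going round ring B, C1′ holds the flavan C2, C2′ a prenyl group, C3′ a free hydroxyl, and O4′/C5′ are bridged by a 2,2-dimethyl-2H-pyran; only C6′ is free. The hard part is this contiguous C,C,O,O,C pattern, above all the prenyl carbon on C2′. It is wedged between the C1′ substituent and O3′, the position least accessible to electrophilic prenylation or to a sigmatropic shift that has another way out. C2 is the sole stereocentre, so nothing in the molecule can relay chirality to it and it must come from a catalyst or an auxiliary. Because it is a benzylic ether carbon para to O4′ it can ionise, which argues for making it as a carbinol and closing ring C at the aryl carbon. The prenyl alkene (which cyclises onto the neighbouring 3′-OH in strong acid), the chromene alkene and the two phenols rule out hydrogenolysis, strong acid and oxidants late in the route. What opens the problem up is that C1′, C2′ and C3′ bear carbon, carbon and oxygen in a row. An aryne spanning C1′–C2′ with the C3′ oxygen beside it is polarised so that a carbon nucleophile enters at C1′ and a carbon electrophile at C2′. A propargyl arene as nucleophile brings C2, C3, C4 and ring A; an allyl halide as electrophile brings the handle for the prenyl group.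

## Retrosynthesis

**29 ⇒ 27 + 28.** The prenyl double bond is cut, so that the prenyl group comes from an allyl group by cross-metathesis with 2-methylbut-2-ene 28. Allyl is the fragment an arylcopper accepts with no SN2/SN2′ ambiguity, and it is a much poorer π-nucleophile than prenyl in the steps in between. Precursor 27 differs from the target by two methyl groups. The forward reaction must touch the terminal alkene and leave the chromene alkene, which is cis-disubstituted, conjugated and next to a quaternary carbon. The step is placed last so that the prenyl group never meets acid.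

**27 ⇒ 26.** The two O–CH2OMe bonds on O7 and O3′ are cut. Methoxymethyl ethers are chosen because the O3′ acetal earlier directs lithiation and polarises the aryne. They survive fluoride, organolithium, hydride and carbonate and leave in dilute acid. Benzyl ethers would need hydrogenolysis, and silyl ethers would not survive fluoride.

**26 ⇒ 25.** The O1–C8a bond is cut, not the C2–O1 bond. Ring closure then takes place at an sp2 carbon and cannot invert or erode the finished carbinol centre. Displacement at C2 by a phenol would pass through a centre with cation character stabilised by O4′. Precursor 25 is acyclic and carries an aryl bromide. The forward step is a copper-catalysed intramolecular etherification to a six-membered ring.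

**25 ⇒ 24.** The C2–H bond is cut. The stereocentre comes from the prochiral aryl ketone 24 by catalytic asymmetric transfer hydrogenation. The two ketone substituents (aryl and CH2CH2Ar) differ strongly, and the catalyst is the only source of asymmetry.

**24 ⇒ 22.** The C2=O bond is traced back to the alkyne of 22 by formal hydration with oxygen on the aryl-bearing carbon. A carbophilic gold or mercury π-acid would give this regiochemistry on a simple aryl alkyne. But 22 is also a 1,6-enyne (the C7 allyl group sits beside the C6 alkynyl group), and electrophilic activation invites cycloisomerisation. The conversion is therefore planned as a hydrometalation: copper hydride places copper on the aryl-bearing carbon, a borane traps it as alkenylboronate 23, and oxidation gives the ketone in the same flask.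

**22 ⇒ 13 + 19 + 20.** This is the strategic cut: C1′–C2 and C2′–C1‴, two bonds on adjacent ring carbons, which is the retron of aryne 21. Stepwise ortho-functionalisation would need halogenation or allylation of C2′ between two substituents. The aryne route instead lets O3′ decide which carbon takes the nucleophile. The precursors are silyl triflate 13, propargyl arene 19 and allyl chloride 20; the step joins both aromatic halves and sets the full ring-B substitution. The forward reaction needs regiocontrol in the acetylide addition and capture of the arylcopper by 20 before it is protonated.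

**13 ⇒ 11 ⇒ 8.** The C7–Si bond and the triflate are traced back to aryl carbamate 8. Directed ortho-metalation goes to the one position flanked by the carbamate and the MOM ether. The pyran ring is already present at this stage: it is a spectator of the aryne step, and building it early removes the need to tell O3′ from O4′ on a late catechol.

**8 ⇒ 7 ⇒ 6 ⇒ 4.** The pyran ring is opened to the aryl 1,1-dimethylpropargyl ether 7 (propargyl Claisen, C5′–C4″ formed and O4′–C2″ re-formed). Carbamate 7 comes from phenol 6, and 6 from aldehyde 4 by Dakin oxidation. The formyl group is a temporary substituent: it first makes the 4-hydroxyl acidic and then becomes the oxygen that leaves as triflate.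

**4 ⇒ 3 ⇒ 1 + 2.** Two O-alkylations remain. The para-formyl group of 3,4-dihydroxybenzaldehyde 1 differentiates the two hydroxyls, so chloride 2 goes on O4 and the MOM group on O3.

**19 ⇒ 17 + 18; 17 ⇒ 16 ⇒ 15 ⇒ 14.** The C3–C4 bond is cut, giving benzylic bromide 17 and ethynylmagnesium bromide 18. Bromide 17 comes from 2-bromo-4-hydroxybenzaldehyde 14 by protection, reduction and bromination. The ring bromine is the later partner for the O1–C8a bond.

## Roads not taken

**Alternative 1:** The pyran bonds (C5′–C4″, O4′–C2″) and the prenyl bond (C2′–C1‴) are cut together, leading back to A1, the 4′-O-(1,1-dimethylpropargyl) 3′-O-(1,1-dimethylallyl) bis-ether of a 7-O-silyl (2S)-flavan catechol.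
- Forward step: heating A1 should run a propargyl Claisen/electrocyclisation to the chromene and a [3,3] shift of the tertiary allyl ether to C2′, giving A2, the 7-O-silyl ether of the target.
- Merits: no metal, both C5 units placed in one operation, the stereocentre already present and untouched, one deprotection left.
- Weak points:
  - A1 needs two different tertiary ethers on adjacent catechol oxygens of a flavan. There is no acidity difference there, unlike in aldehyde 1.
  - The tertiary allyl ether normally comes from partial hydrogenation of a propargyl ether, so the order of etherifications is forced and costs several steps.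
  - Tertiary allyl aryl ethers ionise and lose isoprene on heating.
  - The allyl group leaving O3′ has only the crowded C2′ as ortho terminus. If the dienone does not enolise quickly it can move on by a Cope shift to the free C6′, so the regiochemistry is not enforced.
- Comparison: if the cascade behaves, this endgame is shorter than the chosen one and needs neither the formal hydration nor the metathesis. Against that, the chosen plan fixes C1′ and C2′ by aryne polarisation, not by competition between ortho and para pathways, and it differentiates the oxygens on a cheap aldehyde.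

**Alternative 2:** O1–C2 and C3–C4 are cut with an extra formyl carbon on C3, leading to salicylaldehyde A3 and ring-B enal A4.
- Forward step: a secondary-amine organocatalyst should promote oxa-Michael addition and aldol condensation to the 2-aryl-2H-chromene-3-carbaldehyde A5.
- Merits: convergent, catalytic, and it closes ring C and sets C2 in one step from two aldehydes. In stereocentre economy it is better than the three steps the chosen plan spends on hydration, reduction and C–O coupling.
- Weak points:
  - A5 carries a formyl group and a C3=C4 alkene that the target lacks. Removing them means decarbonylation with RhCl(PPh3)3 and an alkene reduction.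
  - The stereocentre of A5 is allylic, benzylic and on oxygen, so it can racemise by reversible ring opening, more so with the electron-rich ring B.
  - Ring B of A5 has neither prenyl group nor pyran. The C2′ prenylation between C1′ and O3′, which is the real difficulty, is left for later on a complete flavan.
  - The benzyl ether must go by hydrogenolysis before any alkene is introduced.
- Comparison: the chosen plan is longer at C2 but settles the crowded edge of ring B in the coupling step itself.

**Alternative 3:** Both C2–C3 and C2–C1′ are cut at a boron-bearing carbon.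
- Forward step: the chiral-diol boronic ester A6 is homologated with a dichloromethyl carbenoid and a Lewis acid, then treated with the ring-B arylmagnesium bromide A7, to give the secondary benzylic boronic ester A8. Oxidation would give an alcohol of the same kind as 25.
- Merits: auxiliary control of C2 is highly predictable and at least as reliable as transfer hydrogenation. Ring B arrives complete, so neither alkyne hydration nor metathesis is needed, and the ring closure is the same as in the chosen plan.
- Weak points:
  - A7 must already carry the full ring-B pattern, with the metal at C1′ next to the prenyl group. The crowded-edge problem is only moved into the synthesis of A7.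
  - The second migration asks a hindered ortho-substituted aryl group to displace chloride from a secondary α-chloroboronate that epimerises with chloride.
  - The chiral diol is stoichiometric and the carbenoid needs cryogenic conditions.
  - The prenyl group is then present during acidic deprotection.
- Comparison: the chosen plan builds the ring-B substitution and joins the fragments in one catalytic step and uses a catalytic asymmetric reduction. It pays with a formal hydration and a late metathesis.

Key step: step 12

## Route

Step 1
Reactants: 1 3,4-dihydroxybenzaldehyde; 2 3-chloro-3-methylbut-1-yne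
Product: 3 3-hydroxy-4-[(2-methylbut-3-yn-2-yl)oxy]benzaldehyde
Conditions: K2CO3 (1.1 equiv), KI, CuI (cat.), DMF, 50 °C
Reagents that add atoms: none
Why: The 4-hydroxyl, para to the formyl group, is several pK units more acidic than the 3-hydroxyl, so one equivalent of carbonate should give mainly the 4-phenoxide. It is alkylated by the tertiary propargylic chloride (copper-assisted O-propargylation), the known regioselective 4-O-alkylation of this catechol aldehyde.

Step 2
Reactants: 3 3-hydroxy-4-[(2-methylbut-3-yn-2-yl)oxy]benzaldehyde
Product: 4 3-(methoxymethoxy)-4-[(2-methylbut-3-yn-2-yl)oxy]benzaldehyde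
Conditions: MOMCl, i-Pr2NEt, CH2Cl2, 0 °C to rt
Reagents that add atoms: chloromethyl methyl ether, COCCl
Why: Standard acetal protection of the remaining phenol. The MOM oxygen later cooperates in the ortho-lithiation and polarises the aryne.

Step 3
Reactants: 4 3-(methoxymethoxy)-4-[(2-methylbut-3-yn-2-yl)oxy]benzaldehyde
Product: 6 3-(methoxymethoxy)-4-[(2-methylbut-3-yn-2-yl)oxy]phenol, via aryl formate 5 (not isolated)
Conditions: mCPBA, CH2Cl2, 0 °C to rt; then K2CO3 (cat.), MeOH, rt
Reagents that add atoms: 3-chloroperoxybenzoic acid, OOC(=O)c1cccc(Cl)c1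
Why: Dakin-type Baeyer–Villiger oxidation. The para-alkoxy group makes aryl migration win over hydride migration, and the formate is methanolysed in the same pot; the terminal alkyne is inert to the peracid.

Step 4
Reactants: 6 3-(methoxymethoxy)-4-[(2-methylbut-3-yn-2-yl)oxy]phenol
Product: 7 3-(methoxymethoxy)-4-[(2-methylbut-3-yn-2-yl)oxy]phenyl N-(propan-2-yl)carbamate
Conditions: i-PrNCO, Et3N (cat.), CH2Cl2, rt
Reagents that add atoms: isopropyl isocyanate, CC(C)N=C=O
Why: Base-catalysed addition of the phenol to the isocyanate gives an N-monoalkyl carbamate. It is a strong ortho-directing group that can later be removed under mild base.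

Step 5
Reactants: 7 3-(methoxymethoxy)-4-[(2-methylbut-3-yn-2-yl)oxy]phenyl N-(propan-2-yl)carbamate
Product: 8 8-(methoxymethoxy)-2,2-dimethyl-2H-chromen-6-yl N-(propan-2-yl)carbamate
Conditions: o-xylene, 130 °C, sealed vessel
Reagents that add atoms: none
Why: Aromatic propargyl Claisen rearrangement to the only free ortho position (the other carries the MOM ether). Enolisation, a 1,5-hydrogen shift and 6π oxa-electrocyclisation then give the 2,2-dimethyl-2H-chromene; the gem-dimethyl group accelerates the [3,3] shift.

Step 6
Reactants: 8 8-(methoxymethoxy)-2,2-dimethyl-2H-chromen-6-yl N-(propan-2-yl)carbamate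
Product: 11 8-(methoxymethoxy)-2,2-dimethyl-7-(trimethylsilyl)-2H-chromen-6-yl N-(propan-2-yl)carbamate, via N-silyl carbamate 9 (not isolated), via N-silyl C-silyl carbamate 10 (not isolated)
Conditions: TBSOTf, TMEDA, Et2O, 0 °C to rt; n-BuLi, TMEDA, −78 °C; TMSCl, −78 °C to rt; aq. NaHSO4 work-up
Reagents that add atoms: chlorotrimethylsilane, C[Si](C)(C)Cl; tert-butyldimethylsilyl triflate, CC(C)(C)[Si](C)(C)OS(=O)(=O)C(F)(F)F (silicon in 9 and 10 only)
Why: In situ N-silylation keeps the carbamate from fragmenting to isocyanate on deprotonation. Directed ortho-metalation then occurs at C7, the one position flanked by two coordinating oxygen groups, and the aryllithium is silylated; the N–Si bond is hydrolysed on work-up.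

Step 7
Reactants: 11 8-(methoxymethoxy)-2,2-dimethyl-7-(trimethylsilyl)-2H-chromen-6-yl N-(propan-2-yl)carbamate
Product: 13 8-(methoxymethoxy)-2,2-dimethyl-7-(trimethylsilyl)-2H-chromen-6-yl trifluoromethanesulfonate, via silylphenol 12 (not isolated)
Conditions: Et2NH, DBU, MeCN, 40 °C; then PhNTf2, rt
Reagents that add atoms: N-phenylbis(trifluoromethanesulfonimide), O=S(=O)(N(c1ccccc1)S(=O)(=O)C(F)(F)F)C(F)(F)F
Why: DBU triggers E1cB loss of isopropyl isocyanate, which diethylamine scavenges as a urea, and the phenoxide is triflated in the same pot. This is the standard conversion of ortho-silylaryl carbamates into ortho-silylaryl triflates.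

Step 8
Reactants: 14 2-bromo-4-hydroxybenzaldehyde
Product: 15 2-bromo-4-(methoxymethoxy)benzaldehyde
Conditions: MOMCl, i-Pr2NEt, CH2Cl2, 0 °C to rt
Reagents that add atoms: chloromethyl methyl ether, COCCl
Why: Standard MOM protection of the phenol, with the same group as on O3′ so that both leave together at the end.

Step 9
Reactants: 15 2-bromo-4-(methoxymethoxy)benzaldehyde
Product: 16 [2-bromo-4-(methoxymethoxy)phenyl]methanol
Conditions: NaBH4, MeOH, 0 °C
Reagents that add atoms: none
Why: Borohydride reduction of an aryl aldehyde; the aryl bromide and the acetal are inert.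

Step 10
Reactants: 16 [2-bromo-4-(methoxymethoxy)phenyl]methanol
Product: 17 2-bromo-1-(bromomethyl)-4-(methoxymethoxy)benzene
Conditions: CBr4, PPh3, CH2Cl2, 0 °C
Reagents that add atoms: carbon tetrabromide, BrC(Br)(Br)Br
Why: Appel bromination under neutral conditions, chosen over PBr3 or HBr to spare the MOM ether.

Step 11
Reactants: 17 2-bromo-1-(bromomethyl)-4-(methoxymethoxy)benzene; 18 ethynylmagnesium bromide
Product: 19 2-bromo-4-(methoxymethoxy)-1-(prop-2-yn-1-yl)benzene
Conditions: CuBr·SMe2 (10 mol%), excess 18, THF, 0 °C to 60 °C
Reagents that add atoms: none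
Why: Copper-catalysed sp–sp3 coupling of an alkynyl Grignard reagent with a benzylic bromide, a known route to 3-arylprop-1-ynes. The aryl bromide does not undergo halogen–magnesium exchange with the weakly basic acetylide.

Step 12
Reactants: 13 8-(methoxymethoxy)-2,2-dimethyl-7-(trimethylsilyl)-2H-chromen-6-yl trifluoromethanesulfonate; 19 2-bromo-4-(methoxymethoxy)-1-(prop-2-yn-1-yl)benzene; 20 allyl chloride
Product: 22 6-{3-[2-bromo-4-(methoxymethoxy)phenyl]prop-1-yn-1-yl}-8-(methoxymethoxy)-2,2-dimethyl-7-(prop-2-en-1-yl)-2H-chromene, via aryne 21 (not isolated)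
Conditions: CuI (10 mol%), CsF (3 equiv), 20 (3 equiv), MeCN/THF 1:1, 45 °C, slow addition of 13
Reagents that add atoms: none
Why: Fluoride attacks the silicon of 13 and triflate leaves, giving aryne 21 between C6 and C7 of the chromene (C1′ and C2′ of ring B). CuI and CsF convert alkyne 19 into its copper acetylide, which adds across the strained triple bond. The C8–O bond beside C7 withdraws σ-density and distorts the aryne so that C6 is the more electrophilic carbon; the alkynyl group therefore bonds to C6 and copper to C7, where the developing negative charge lies next to oxygen. This regioselectivity is the one the step needs, and the MOM-oxy group alone secures it. The arylcopper is then allylated by 20, through a trivalent allylcopper intermediate and reductive elimination, which forms the C7–CH2 bond and returns monovalent copper halide. The closest known reaction type is the CuI-catalysed three-component coupling of arynes from ortho-silylaryl triflates with terminal alkynes and allylic chlorides to 1-allyl-2-alkynylarenes. No ring is closed and no stereocentre is formed. Allylation must outrun protonation of the arylcopper by a second molecule of 19, so 20 is used in excess and 13 is added slowly; the aryl bromide, the acetals and the chromene alkene are spectators.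

Step 13
Reactants: 22 6-{3-[2-bromo-4-(methoxymethoxy)phenyl]prop-1-yn-1-yl}-8-(methoxymethoxy)-2,2-dimethyl-7-(prop-2-en-1-yl)-2H-chromene
Product: 24 3-[2-bromo-4-(methoxymethoxy)phenyl]-1-[8-(methoxymethoxy)-2,2-dimethyl-7-(prop-2-en-1-yl)-2H-chromen-6-yl]propan-1-one, via alkenylboronate 23 (not isolated)
Conditions: CuCl (5 mol%), 4,5-bis{bis[3,5-bis(trifluoromethyl)phenyl]phosphino}-9,9-dimethylxanthene (5 mol%), NaOtBu (10 mol%), HBpin (1.2 equiv), toluene, rt; then 30% H2O2, pH 7 phosphate buffer, THF, 0 °C
Reagents that add atoms: hydrogen peroxide, OO (the ketone oxygen); pinacolborane, B1OC(C)(C)C(C)(C)O1 (boron in 23 only, hydrogen at C3 of 24)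
Why: Copper hydride adds syn to the aryl alkyne with copper on the aryl-bearing carbon, and σ-bond metathesis with the borane gives the α-aryl alkenylboronate. This is the known α-selective copper-hydride hydroboration of 1-aryl-1-alkynes, and buffered peroxide oxidation then gives the enol and hence the aryl ketone. The alkyne is never activated electrophilically, so the neighbouring allyl group cannot enter an enyne cyclisation; the unactivated terminal alkene and the aryl bromide react far more slowly with copper hydride.

Step 14
Reactants: 24 3-[2-bromo-4-(methoxymethoxy)phenyl]-1-[8-(methoxymethoxy)-2,2-dimethyl-7-(prop-2-en-1-yl)-2H-chromen-6-yl]propan-1-one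
Product: 25 (1S)-3-[2-bromo-4-(methoxymethoxy)phenyl]-1-[8-(methoxymethoxy)-2,2-dimethyl-7-(prop-2-en-1-yl)-2H-chromen-6-yl]propan-1-ol
Conditions: RuCl[(S,S)-TsDPEN](p-cymene) (2 mol%), HCO2H/Et3N 5:2, DMF, 40 °C
Reagents that add atoms: none
Why: Noyori asymmetric transfer hydrogenation. In the six-membered Ru–H/N–H transition state the ketone aryl group lies under the η6-arene, and the (S,S)-catalyst should deliver hydride to the face that gives the (S)-carbinol, the same sense as for acetophenone; alkenes and the aryl bromide are not reduced.

Step 15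
Reactants: 25 (1S)-3-[2-bromo-4-(methoxymethoxy)phenyl]-1-[8-(methoxymethoxy)-2,2-dimethyl-7-(prop-2-en-1-yl)-2H-chromen-6-yl]propan-1-ol
Product: 26 (2S)-7-(methoxymethoxy)-2-[8-(methoxymethoxy)-2,2-dimethyl-7-(prop-2-en-1-yl)-2H-chromen-6-yl]-3,4-dihydro-2H-chromene
Conditions: CuI (10 mol%), 3,4,7,8-tetramethyl-1,10-phenanthroline (20 mol%), Cs2CO3, toluene, 110 °C, argon
Reagents that add atoms: none
Why: Ullmann-type intramolecular C–O coupling of the monovalent copper alkoxide with the aryl bromide closes the six-membered ring C. The bond forms at the aryl carbon, so the carbinol centre is not touched and its (S) configuration is retained.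

Step 16
Reactants: 26 (2S)-7-(methoxymethoxy)-2-[8-(methoxymethoxy)-2,2-dimethyl-7-(prop-2-en-1-yl)-2H-chromen-6-yl]-3,4-dihydro-2H-chromene
Product: 27 (2S)-2-[8-hydroxy-2,2-dimethyl-7-(prop-2-en-1-yl)-2H-chromen-6-yl]-3,4-dihydro-2H-chromen-7-ol
Conditions: 2 M aq. HCl, MeOH/THF, 40 °C
Reagents that add atoms: none
Why: Acid-catalysed acetal exchange with methanol removes both MOM groups. It is done while the side chain is still allyl, which does not cyclise onto the new 3′-OH as a prenyl group could, and dilute acid at this temperature should leave the chromene and the flavan ether intact.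

Step 17
Reactants: 27 (2S)-2-[8-hydroxy-2,2-dimethyl-7-(prop-2-en-1-yl)-2H-chromen-6-yl]-3,4-dihydro-2H-chromen-7-ol; 28 2-methylbut-2-ene
Product: 29 Kazinol B, (2S)-2-[8-hydroxy-2,2-dimethyl-7-(3-methylbut-2-en-1-yl)-2H-chromen-6-yl]-3,4-dihydro-2H-chromen-7-ol
Conditions: second-generation Grubbs catalyst RuCl2(=CHPh)(PCy3)(H2IMes) (5 mol%), 28 (large excess), CH2Cl2, 40 °C
Reagents that add atoms: none
Why: Olefin cross-metathesis of the terminal allyl group with excess trisubstituted alkene gives the prenyl group and propene. The chromene alkene is cis-disubstituted, conjugated and next to a quaternary carbon and should not enter the catalytic cycle; free phenols are tolerated.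

## Compound list

1 | 3,4-dihydroxybenzaldehyde | O=Cc1ccc(O)c(O)c1 | starting material
2 | 3-chloro-3-methylbut-1-yne | C#CC(C)(C)Cl | starting material
3 | 3-hydroxy-4-[(2-methylbut-3-yn-2-yl)oxy]benzaldehyde | O=Cc1ccc(OC(C)(C)C#C)c(O)c1 | intermediate
4 | 3-(methoxymethoxy)-4-[(2-methylbut-3-yn-2-yl)oxy]benzaldehyde | O=Cc1ccc(OC(C)(C)C#C)c(OCOC)c1 | intermediate
5 | 3-(methoxymethoxy)-4-[(2-methylbut-3-yn-2-yl)oxy]phenyl formate | O=COc1ccc(OC(C)(C)C#C)c(OCOC)c1 | intermediate
6 | 3-(methoxymethoxy)-4-[(2-methylbut-3-yn-2-yl)oxy]phenol | Oc1ccc(OC(C)(C)C#C)c(OCOC)c1 | intermediate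
7 | 3-(methoxymethoxy)-4-[(2-methylbut-3-yn-2-yl)oxy]phenyl N-(propan-2-yl)carbamate | CC(C)NC(=O)Oc1ccc(OC(C)(C)C#C)c(OCOC)c1 | intermediate
8 | 8-(methoxymethoxy)-2,2-dimethyl-2H-chromen-6-yl N-(propan-2-yl)carbamate | CC(C)NC(=O)Oc1cc2C=CC(C)(C)Oc2c(OCOC)c1 | intermediate
9 | 8-(methoxymethoxy)-2,2-dimethyl-2H-chromen-6-yl N-(tert-butyldimethylsilyl)-N-(propan-2-yl)carbamate | CC(C)N([Si](C)(C)C(C)(C)C)C(=O)Oc1cc2C=CC(C)(C)Oc2c(OCOC)c1 | intermediate
10 | 8-(methoxymethoxy)-2,2-dimethyl-7-(trimethylsilyl)-2H-chromen-6-yl N-(tert-butyldimethylsilyl)-N-(propan-2-yl)carbamate | CC(C)N([Si](C)(C)C(C)(C)C)C(=O)Oc1cc2C=CC(C)(C)Oc2c(OCOC)c1[Si](C)(C)C | intermediate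
11 | 8-(methoxymethoxy)-2,2-dimethyl-7-(trimethylsilyl)-2H-chromen-6-yl N-(propan-2-yl)carbamate | CC(C)NC(=O)Oc1cc2C=CC(C)(C)Oc2c(OCOC)c1[Si](C)(C)C | intermediate
12 | 8-(methoxymethoxy)-2,2-dimethyl-7-(trimethylsilyl)-2H-chromen-6-ol | Oc1cc2C=CC(C)(C)Oc2c(OCOC)c1[Si](C)(C)C | intermediate
13 | 8-(methoxymethoxy)-2,2-dimethyl-7-(trimethylsilyl)-2H-chromen-6-yl trifluoromethanesulfonate | O=S(=O)(Oc1cc2C=CC(C)(C)Oc2c(OCOC)c1[Si](C)(C)C)C(F)(F)F | intermediate
14 | 2-bromo-4-hydroxybenzaldehyde | O=Cc1ccc(O)cc1Br | starting material
15 | 2-bromo-4-(methoxymethoxy)benzaldehyde | O=Cc1ccc(OCOC)cc1Br | intermediate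
16 | [2-bromo-4-(methoxymethoxy)phenyl]methanol | OCc1ccc(OCOC)cc1Br | intermediate
17 | 2-bromo-1-(bromomethyl)-4-(methoxymethoxy)benzene | BrCc1ccc(OCOC)cc1Br | intermediate
18 | ethynylmagnesium bromide | C#C[Mg]Br | starting material
19 | 2-bromo-4-(methoxymethoxy)-1-(prop-2-yn-1-yl)benzene | C#CCc1ccc(OCOC)cc1Br | intermediate
20 | allyl chloride (3-chloroprop-1-ene) | C=CCCl | starting material
21 | 6,7-didehydro-8-(methoxymethoxy)-2,2-dimethyl-2H-chromene (aryne) | C1#CC(OCOC)=C2OC(C)(C)C=CC2=C1 | intermediate
22 | 6-{3-[2-bromo-4-(methoxymethoxy)phenyl]prop-1-yn-1-yl}-8-(methoxymethoxy)-2,2-dimethyl-7-(prop-2-en-1-yl)-2H-chromene | C=CCc1c(C#CCc3ccc(OCOC)cc3Br)cc2C=CC(C)(C)Oc2c1OCOC | intermediate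
23 | 2-{(1Z)-3-[2-bromo-4-(methoxymethoxy)phenyl]-1-[8-(methoxymethoxy)-2,2-dimethyl-7-(prop-2-en-1-yl)-2H-chromen-6-yl]prop-1-en-1-yl}-4,4,5,5-tetramethyl-1,3,2-dioxaborolane | C=CCc1c(/C(B3OC(C)(C)C(C)(C)O3)=C\Cc3ccc(OCOC)cc3Br)cc2C=CC(C)(C)Oc2c1OCOC | intermediate
24 | 3-[2-bromo-4-(methoxymethoxy)phenyl]-1-[8-(methoxymethoxy)-2,2-dimethyl-7-(prop-2-en-1-yl)-2H-chromen-6-yl]propan-1-one | C=CCc1c(C(=O)CCc3ccc(OCOC)cc3Br)cc2C=CC(C)(C)Oc2c1OCOC | intermediate
25 | (1S)-3-[2-bromo-4-(methoxymethoxy)phenyl]-1-[8-(methoxymethoxy)-2,2-dimethyl-7-(prop-2-en-1-yl)-2H-chromen-6-yl]propan-1-ol | C=CCc1c([C@@H](O)CCc3ccc(OCOC)cc3Br)cc2C=CC(C)(C)Oc2c1OCOC | intermediate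
26 | (2S)-7-(methoxymethoxy)-2-[8-(methoxymethoxy)-2,2-dimethyl-7-(prop-2-en-1-yl)-2H-chromen-6-yl]-3,4-dihydro-2H-chromene | C=CCc1c([C@@H]2CCc3ccc(OCOC)cc3O2)cc2C=CC(C)(C)Oc2c1OCOC | intermediate
27 | (2S)-2-[8-hydroxy-2,2-dimethyl-7-(prop-2-en-1-yl)-2H-chromen-6-yl]-3,4-dihydro-2H-chromen-7-ol | C=CCc1c([C@@H]2CCc3ccc(O)cc3O2)cc2C=CC(C)(C)Oc2c1O | intermediate
28 | 2-methylbut-2-ene | CC=C(C)C | starting material
29 | Kazinol B, (2S)-2-[8-hydroxy-2,2-dimethyl-7-(3-methylbut-2-en-1-yl)-2H-chromen-6-yl]-3,4-dihydro-2H-chromen-7-ol | CC(C)=CCc1c([C@@H]2CCc3ccc(O)cc3O2)cc2c(c1O)OC(C)(C)C=C2 | target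

## Step count and risks

Total: 17 steps. Longest linear sequence: 13 steps (steps 1–7, then 12–17); the alkyne branch (steps 8–11) joins at step 12.

**Step 12 (key step).** The CH2 of 19 is both benzylic and propargylic, so fluoride may isomerise the alkyne to an allene before or after acetylide formation. The arylcopper may also be protonated instead of allylated, and the acetylide may be allylated directly. Fallback, setting out from 13, 20 and 17 and returning at 22: the three-component coupling is run with (triisopropylsilyl)acetylene, which has no acidic methylene, to give 7-(prop-2-en-1-yl)-8-(methoxymethoxy)-2,2-dimethyl-6-[(triisopropylsilyl)ethynyl]-2H-chromene F1. Desilylation with Bu4NF gives 6-ethynyl-8-(methoxymethoxy)-2,2-dimethyl-7-(prop-2-en-1-yl)-2H-chromene F2. Its magnesium acetylide (EtMgBr) is coupled with benzylic bromide 17 under CuBr·SMe2 catalysis to give 22. The aryne still sets the ring-B pattern; only the C3–C4 bond is made afterwards.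

**Step 13.** Hydrocupration may lose regiocontrol, which would put boron on C3 and lead to the benzyl ketone isomer. Copper hydride may also add to the styrene-like chromene alkene, or the catalytic alkoxide may isomerise the skipped alkyne. Fallback, from 22 directly to 24: Markovnikov hydration with Ph3PAuNTf2 in aqueous methanol, where the para oxygen O4′ directs water to C2. Methanol is used as solvent so that solvent capture competes with cyclisation of the 1,6-enyne, which is the reason this is the second choice. No new compound is involved.

**Step 15.** Oxidative addition to the electron-rich aryl bromide may be slow, so that copper-mediated dehydrogenation of the benzylic alcohol back to 24 or protodebromination competes. Fallback, setting out from 24 and returning at 26, with the C2–O1 bond formed instead: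
- Hydroxylation of the aryl bromide (Pd2(dba)3, t-BuXPhos, KOH, dioxane/water) gives 3-[2-hydroxy-4-(methoxymethoxy)phenyl]-1-[8-(methoxymethoxy)-2,2-dimethyl-7-(prop-2-en-1-yl)-2H-chromen-6-yl]propan-1-one F3.
- Transfer hydrogenation with RuCl[(R,R)-TsDPEN](p-cymene) gives (1R)-3-[2-hydroxy-4-(methoxymethoxy)phenyl]-1-[8-(methoxymethoxy)-2,2-dimethyl-7-(prop-2-en-1-yl)-2H-chromen-6-yl]propan-1-ol F4.
- Mitsunobu cyclisation (PPh3, DIAD, THF, 0 °C) closes ring C with inversion to 26. The known weakness here is partial loss of enantiopurity through ionisation of the electron-rich benzylic centre.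

**Step 11.** The product may isomerise to the arylallene under the basic Grignard conditions, and the product acetylide may be benzylated a second time. Fallback, setting out from 17 and returning at 19: coupling with (trimethylsilyl)ethynylmagnesium bromide under CuBr·SMe2 gives {3-[2-bromo-4-(methoxymethoxy)phenyl]prop-1-yn-1-yl}trimethylsilane F5, which is desilylated with K2CO3 in methanol at 0 °C.

**Step 17.** Ruthenium hydride species may move the allyl double bond into conjugation with ring B, and the free ortho phenol may slow the catalyst. Fallback, setting out from 26 and returning at 29: the metathesis is run on the protected flavan to give (2S)-7-(methoxymethoxy)-2-[8-(methoxymethoxy)-2,2-dimethyl-7-(3-methylbut-2-en-1-yl)-2H-chromen-6-yl]-3,4-dihydro-2H-chromene F6, and the MOM groups are then removed with dilute HCl in methanol at room temperature. The prenyl group is then exposed to acid, so the mildest workable conditions are needed.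

## Further compounds

F1 | step 12 | 8-(methoxymethoxy)-2,2-dimethyl-7-(prop-2-en-1-yl)-6-[(triisopropylsilyl)ethynyl]-2H-chromene | C=CCc1c(C#C[Si](C(C)C)(C(C)C)C(C)C)cc2C=CC(C)(C)Oc2c1OCOC
F2 | step 12 | 6-ethynyl-8-(methoxymethoxy)-2,2-dimethyl-7-(prop-2-en-1-yl)-2H-chromene | C=CCc1c(C#C)cc2C=CC(C)(C)Oc2c1OCOC
F0 | step 13 | none | none
F3 | step 15 | 3-[2-hydroxy-4-(methoxymethoxy)phenyl]-1-[8-(methoxymethoxy)-2,2-dimethyl-7-(prop-2-en-1-yl)-2H-chromen-6-yl]propan-1-one | C=CCc1c(C(=O)CCc3ccc(OCOC)cc3O)cc2C=CC(C)(C)Oc2c1OCOC
F4 | step 15 | (1R)-3-[2-hydroxy-4-(methoxymethoxy)phenyl]-1-[8-(methoxymethoxy)-2,2-dimethyl-7-(prop-2-en-1-yl)-2H-chromen-6-yl]propan-1-ol | C=CCc1c([C@H](O)CCc3ccc(OCOC)cc3O)cc2C=CC(C)(C)Oc2c1OCOC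
F5 | step 11 | {3-[2-bromo-4-(methoxymethoxy)phenyl]prop-1-yn-1-yl}trimethylsilane | C[Si](C)(C)C#CCc1ccc(OCOC)cc1Br
F6 | step 17 | (2S)-7-(methoxymethoxy)-2-[8-(methoxymethoxy)-2,2-dimethyl-7-(3-methylbut-2-en-1-yl)-2H-chromen-6-yl]-3,4-dihydro-2H-chromene | CC(C)=CCc1c([C@@H]2CCc3ccc(OCOC)cc3O2)cc2C=CC(C)(C)Oc2c1OCOC
A1 | alternative 1 | (2S)-7-[(tert-butyldimethylsilyl)oxy]-2-{3-[(2-methylbut-3-en-2-yl)oxy]-4-[(2-methylbut-3-yn-2-yl)oxy]phenyl}-3,4-dihydro-2H-chromene | C#CC(C)(C)Oc1ccc([C@@H]2CCc3ccc(O[Si](C)(C)C(C)(C)C)cc3O2)cc1OC(C)(C)C=C
A2 | alternative 1 | 7-O-(tert-butyldimethylsilyl) Kazinol B | CC(C)=CCc1c([C@@H]2CCc3ccc(O[Si](C)(C)C(C)(C)C)cc3O2)cc2C=CC(C)(C)Oc2c1O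
A3 | alternative 2 | 2-hydroxy-4-[(triisopropylsilyl)oxy]benzaldehyde | O=Cc1ccc(O[Si](C(C)C)(C(C)C)C(C)C)cc1O
A4 | alternative 2 | (2E)-3-[4-(benzyloxy)-3-(methoxymethoxy)phenyl]prop-2-enal | O=C/C=C/c1ccc(OCc2ccccc2)c(OCOC)c1
A5 | alternative 2 | (2R)-2-[4-(benzyloxy)-3-(methoxymethoxy)phenyl]-7-[(triisopropylsilyl)oxy]-2H-chromene-3-carbaldehyde (same spatial arrangement at C2 as the target) | COCOc1cc([C@@H]2C(C=O)=Cc3ccc(O[Si](C(C)C)(C(C)C)C(C)C)cc3O2)ccc1OCc1ccccc1
A6 | alternative 3 | (4S,5S)-2-{2-[2-bromo-4-(methoxymethoxy)phenyl]ethyl}-4,5-dicyclohexyl-1,3,2-dioxaborolane | COCOc1ccc(CCB2O[C@@H](C3CCCCC3)[C@H](C3CCCCC3)O2)c(Br)c1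
A7 | alternative 3 | [8-(methoxymethoxy)-2,2-dimethyl-7-(3-methylbut-2-en-1-yl)-2H-chromen-6-yl]magnesium bromide | CC(C)=CCc1c([Mg]Br)cc2C=CC(C)(C)Oc2c1OCOC
A8 | alternative 3 | (4S,5S)-2-{(1S)-3-[2-bromo-4-(methoxymethoxy)phenyl]-1-[8-(methoxymethoxy)-2,2-dimethyl-7-(3-methylbut-2-en-1-yl)-2H-chromen-6-yl]propyl}-4,5-dicyclohexyl-1,3,2-dioxaborolane | COCOc1ccc(CC[C@H](B2O[C@@H](C3CCCCC3)[C@H](C3CCCCC3)O2)c2cc3C=CC(C)(C)Oc3c(OCOC)c2CC=C(C)C)c(Br)c1
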